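**Strategy.** Everything rests on cutting C6–C10 of the seven-membered ring. With oxygen on C6 and a carbonyl on C9 this bond is that of an aldol, so the 5-7 skeleton is the retro-aldol product of a cyclobutanol C1–C5–C6–C10. The key step exploits that C1 and C5 are the α- and β-carbons of the ring A C2 enone: irradiating (S)-4-silyloxy-2-methylcyclopentenone with a 1-benzyloxycyclopentene carrying the C8 methyl and a benzyl-protected C9 carbinol forms C1–C10 and C5–C6 at once and sets quaternary C1 anti to the C4 silyloxy group. The partner's regiochemistry is locked by α′-methylation of a vinylogous ester.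

Key step: step 7

Numbering: C1 = quaternary ring-fusion carbon (methyl), C2–C4 = ring A, C5 = ring-fusion CH, C6–C10 = rest of the seven-membered ring (C10 bonded to C1); β = face of the C1 methyl.

Remark: partner 9 is racemic and used as its cis/trans mixture; C9 is erased in step 10 and C8 in step 15, so 10–18 are C8 (10–12 also C9) epimer mixtures, and 10–13 are drawn as the expected cis-anti-cis adduct.

Step 1
Reactants: 1 (S)-4-(tert-butyldimethylsilyloxy)cyclopent-2-en-1-one
Product: 2 (S)-4-(tert-butyldimethylsilyloxy)-2-iodocyclopent-2-en-1-one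
Conditions: I2, pyridine, CH2Cl2, 0 °C → rt
Reagents that add atoms: iodine, II
Why: Pyridine adds to the enone in a Baylis–Hillman-type manner, the enolate is iodinated and pyridine is expelled (α-iodination of an enone), which should leave the C4 stereocentre and the β-silyloxy group untouched.

Step 2
Reactants: 2 (S)-4-(tert-butyldimethylsilyloxy)-2-iodocyclopent-2-en-1-one
Product: 3 (S)-4-(tert-butyldimethylsilyloxy)-2-methylcyclopent-2-en-1-one
Conditions: MeZnCl, Pd(PPh3)4 (5 mol %), THF, 0 °C → rt
Reagents that add atoms: methylzinc chloride, C[Zn]Cl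
Why: Negishi coupling of the electron-poor alkenyl iodide (oxidative addition to zerovalent palladium, transmetalation, reductive elimination) should be fast under neutral conditions, avoiding the base that would eliminate the silyloxy group.

Step 3
Reactants: 4 cyclopentane-1,3-dione
Product: 5 3-(benzyloxy)cyclopent-2-en-1-one
Conditions: BnOH, TsOH·H2O (cat.), toluene, reflux, Dean–Stark trap
Reagents that add atoms: benzyl alcohol, OCc1ccccc1
Why: Acid-catalysed condensation of the enolised, symmetric 1,3-dione with the alcohol under water removal gives the vinylogous ester, with no regiochemical question at this stage.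

Step 4
Reactants: 5 3-(benzyloxy)cyclopent-2-en-1-one
Product: 7 3-(benzyloxy)-5-methylcyclopent-2-en-1-one, via lithium dienolate 6 (not isolated)
Conditions: LiN(iPr)2, THF, −78 °C; MeI, −78 → −20 °C
Reagents that add atoms: methyl iodide, CI
Why: Kinetic α′-deprotonation and C-methylation of a vinylogous ester (Stork–Danheiser alkylation) puts the methyl next to the carbonyl that becomes C9, so the C6-oxygen/C10/C9/C8-methyl pattern is fixed unambiguously; the new centre is racemic and is erased in step 15.

Step 5
Reactants: 7 3-(benzyloxy)-5-methylcyclopent-2-en-1-one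
Product: 8 3-(benzyloxy)-5-methylcyclopent-2-en-1-ol (cis/trans mixture)
Conditions: LiAlH4, Et2O, −20 °C; aqueous NaOH work-up
Reagents that add atoms: none
Why: Hydride adds 1,2 to the vinylogous ester carbonyl and a basic work-up should keep the acid-labile 3-alkoxy allylic alcohol intact (1,2-reduction); the carbinol configuration is irrelevant because C9 is re-oxidised in step 10.

Step 6
Reactants: 8 3-(benzyloxy)-5-methylcyclopent-2-en-1-ol
Product: 9 1,3-bis(benzyloxy)-4-methylcyclopent-1-ene (cis/trans mixture)
Conditions: NaH, BnBr, Bu4NI (cat.), THF, 0 °C → rt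
Reagents that add atoms: benzyl bromide, BrCc1ccccc1
Why: Williamson etherification under basic conditions protects the C9 carbinol without exposing the enol ether to acid and gives an electron-rich alkene that does not absorb above 300 nm.

Step 7
Reactants: 3 (S)-4-(tert-butyldimethylsilyloxy)-2-methylcyclopent-2-en-1-one; 9 1,3-bis(benzyloxy)-4-methylcyclopent-1-ene
Product: 10 cis-anti-cis 5-4-5 tricyclic photoadduct (C2 ketone; 4β-OTBS; 1β-methyl; 5β-H; 6-OBn; 9-OBn; 8-methyl)
Conditions: hν (medium-pressure mercury lamp, Pyrex filter, λ > 300 nm), 9 (4 equiv), MeCN, −30 °C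
Reagents that add atoms: none
Why: n→π* excitation and intersystem crossing give the enone triplet, which bonds through its β-carbon C5 to the oxygen-bearing C6 of the enol ether and, after spin inversion of the 1,4-diradical, closes C1–C10; this is an enone–alkene [2+2] photocycloaddition, the first stage of a de Mayo sequence. The cyclobutane C1–C5–C6–C10 closes by diradical recombination and is necessarily cis-fused to both five-membered rings. C1 and C5 are set by approach of the alkene to the enone face opposite the C4 silyloxy group, which places the C1 methyl β; C6 and C10 follow from the cis fusion of the cyclopentene and, like C8 and C9, are erased later. The step needs head-to-tail regiochemistry and anti facial selectivity. The first should be secured by the donor oxygen on C6 (the oxygen-bearing terminus of an enol ether ends on the enone β-carbon), the second by the γ-silyloxy stereocentre. The alkene is transparent at the irradiation wavelength and used in excess, which should suppress enone dimerisation.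

Step 8
Reactants: 10 cis-anti-cis 5-4-5 tricyclic photoadduct
Product: 11 C2 ethylene ketal of the photoadduct
Conditions: TMSOCH2CH2OTMS, TMSOTf (5 mol %), CH2Cl2, −78 → −20 °C; pyridine quench
Reagents that add atoms: 1,2-bis(trimethylsilyloxy)ethane, C[Si](C)(C)OCCO[Si](C)(C)C
Why: Silyl triflate-catalysed ketalisation with the bis-silyl ether of ethylene glycol should convert the hindered cyclopentanone at low temperature without disturbing silyl or benzyl ethers, masking C2 against β-elimination of the C4 oxygen and against the later reductions.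

Step 9
Reactants: 11 C2 ethylene ketal of the photoadduct
Product: 12 tricyclic 6,9-diol (C2 ketal; 4β-OTBS)
Conditions: H2 (1 atm), Pd/C, EtOAc, rt
Reagents that add atoms: none
Why: Hydrogenolysis cleaves both benzyl ethers (tertiary at C6, secondary at C9) while ketal, silyl ether and cyclobutane are inert, unmasking the 1,3-diol of the latent aldol.

Step 10
Reactants: 12 tricyclic 6,9-diol
Product: 14 cis-fused 6,9-dione (C2 ketal; 4β-OTBS; 5β-H), via cyclobutanol ketone 13 (not isolated)
Conditions: Dess–Martin periodinane, pyridine, CH2Cl2, 0 °C → rt; then Et3N, rt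
Reagents that add atoms: none
Why: Dess–Martin oxidation touches only the secondary C9 carbinol, and the resulting β-hydroxy ketone should undergo strain-driven retro-aldol cleavage of C6–C10 on mild base (de Mayo fragmentation), opening the seven-membered ring as the still cis-fused 6,9-dione.

Step 11
Reactants: 14 cis-fused 6,9-dione
Product: 15 cis-fused 4β-hydroxy-6,9-dione (C2 ketal)
Conditions: HF·pyridine, pyridine, THF, 0 °C → rt
Reagents that add atoms: none
Why: Buffered fluoride desilylation frees the C4 hydroxyl without generating an alkoxide, so retro-aldol opening of ring A, dehydration and ketal loss should be avoided.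

Step 12
Reactants: 15 cis-fused 4β-hydroxy-6,9-dione
Product: 16 trans-fused 4β-hydroxy-6,9-dione (5α-H)
Conditions: DBU (0.2 equiv), toluene, rt
Reagents that add atoms: none
Why: Reversible enolisation of the C6 ketone toward C5 (base-mediated epimerisation) should settle on the trans ring fusion, which is the usual thermodynamic preference of such angularly methylated hydroazulenones and the only isomer in which the C4 hydroxyl can hydrogen-bond to the C6 carbonyl in an aprotic medium.

Step 13
Reactants: 16 trans-fused 4β-hydroxy-6,9-dione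
Product: 17 4β-acetoxy-6α-hydroxy-9-ketone (C2 ketal; trans-fused)
Conditions: SmI2 (0.3 equiv), CH3CHO (8 equiv), THF, −10 °C
Reagents that add atoms: acetaldehyde, CC=O
Why: In this Evans–Tishchenko reduction the samarium-bound hemiacetal on O4 delivers hydride through a chair transition state to the β-face of the C6 carbonyl only, which should give the 6α-carbinol, leave the remote C9 ketone untouched and cap O4 as its acetate.

Step 14
Reactants: 17 4β-acetoxy-6α-hydroxy-9-ketone
Product: 18 4β-acetoxy-6α-(4-methoxybenzoyloxy)-9-ketone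
Conditions: 4-MeOC6H4COCl, DMAP (cat.), pyridine, CH2Cl2, 0 °C → rt
Reagents that add atoms: 4-methoxybenzoyl chloride, COc1ccc(cc1)C(Cl)=O
Why: Acylation of the only free (equatorial, secondary) hydroxyl installs the final anisate while O4 is blocked as the acetate.

Step 15
Reactants: 18 4β-acetoxy-6α-(4-methoxybenzoyloxy)-9-ketone
Product: 19 C9 enol triflate with C8=C9
Conditions: Tf2O, 2,6-di-tert-butyl-4-methylpyridine, CH2Cl2, 0 °C → rt
Reagents that add atoms: triflic anhydride, FC(F)(F)S(=O)(=O)OS(=O)(=O)C(F)(F)F
Why: O-triflation of the single ketone and loss of the C8 proton (enol triflate formation) should give the more substituted alkenyl triflate rather than the one toward the neopentyl C10, under non-nucleophilic conditions that spare esters and ketal; the C8 stereocentre is erased here.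

Step 16
Reactants: 19 C9 enol triflate
Product: 20 4β-acetoxy-6α-(4-methoxybenzoyloxy)-8-ene (C2 ketal)
Conditions: Pd(OAc)2 (5 mol %), PPh3, Bu3N, HCO2H, DMF, 60 °C
Reagents that add atoms: none
Why: Oxidative addition of the alkenyl triflate to zerovalent palladium, formate exchange, decarboxylation and reductive elimination (palladium-catalysed formate reduction) replace the triflate by hydrogen and fix the C8=C9 alkene in place.

Step 17
Reactants: 20 4β-acetoxy-6α-(4-methoxybenzoyloxy)-8-ene
Product: 21 4β-hydroxy-6α-(4-methoxybenzoyloxy)-8-ene (C2 ketal)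
Conditions: K2CO3 (0.5 equiv), MeOH, 0 °C
Reagents that add atoms: none
Why: Base-catalysed methanolysis cleaves the alkyl acetate much faster than the electron-rich aryl ester, and the low temperature should limit acyl migration to O4.

Step 18
Reactants: 21 4β-hydroxy-6α-(4-methoxybenzoyloxy)-8-ene
Product: 22 C4 ketone (C2 ketal; 6α-anisate; 8-ene)
Conditions: Dess–Martin periodinane, pyridine, CH2Cl2, 0 °C
Reagents that add atoms: none
Why: Dess–Martin oxidation under buffered, non-basic conditions should give the C4 ketone without epimerising C5 or eliminating the β-acyloxy group.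

Step 19
Reactants: 22 C4 ketone
Product: 23 4β-hydroxy-4α-isopropyl compound (C2 ketal; 6α-anisate; 8-ene)
Conditions: iPrMgCl, CeCl3 (anhydrous), THF, −78 °C
Reagents that add atoms: isopropylmagnesium chloride, CC(C)[Mg]Cl
Why: The weakly basic organocerium reagent should add to the enolisable ketone faster than to the esters (1,2-addition), from the α-face opposite the angular C1 methyl and the C5–C6 bond, which sets the 4β-hydroxy-4α-isopropyl centre.

Step 20
Reactants: 23 4β-hydroxy-4α-isopropyl compound
Product: 24 C2 ketone (4β-hydroxy-4α-isopropyl; 6α-anisate; 8-ene)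
Conditions: PPTS, THF/H2O (4:1), 50 °C
Reagents that add atoms: water, O
Why: Mild acid hydrolysis of the dioxolane returns the C2 ketone, the acid being too weak to dehydrate the tertiary β-hydroxy ketone or move the alkene.

Step 21
Reactants: 24 C2 ketone
Product: 25 2β,4β-diol 6α-anisate
Conditions: NaBH4, MeOH, −20 °C
Reagents that add atoms: none
Why: Borohydride should attack the cyclopentanone from the α-face, anti to the adjacent angular methyl as in 17-oxo steroids (hydride reduction), giving the 2β-carbinol and leaving the ester alone.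

Step 22
Reactants: 25 2β,4β-diol 6α-anisate
Product: 26 CNP0204191.1 (2β-angelate, 4β-hydroxy-4α-isopropyl, 6α-anisate, 8-ene)
Conditions: angelic acid, 2,4,6-trichlorobenzoyl chloride, Et3N, toluene, rt; then 25, 80 °C
Reagents that add atoms: angelic acid ((Z)-2-methylbut-2-enoic acid), C/C=C(/C)C(=O)O
Why: Yamaguchi esterification through the mixed trichlorobenzoic anhydride acylates the secondary C2 hydroxyl (the tertiary C4 hydroxyl is inert) without a nucleophilic catalyst, so the Z-alkene should not isomerise to the tiglate.

**Compound list**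

1 | (S)-4-(tert-butyldimethylsilyloxy)cyclopent-2-en-1-one | O=C1C[C@H](O[Si](C)(C)C(C)(C)C)C=C1 | starting material
2 | (S)-4-(tert-butyldimethylsilyloxy)-2-iodocyclopent-2-en-1-one | O=C1C[C@H](O[Si](C)(C)C(C)(C)C)C=C1I | intermediate
3 | (S)-4-(tert-butyldimethylsilyloxy)-2-methylcyclopent-2-en-1-one | O=C1C[C@H](O[Si](C)(C)C(C)(C)C)C=C1C | intermediate
4 | cyclopentane-1,3-dione | O=C1CCC(=O)C1 | starting material
5 | 3-(benzyloxy)cyclopent-2-en-1-one | O=C1CCC(OCc2ccccc2)=C1 | intermediate
6 | lithium 4-(benzyloxy)cyclopenta-1,4-dien-1-olate (not isolated) | [Li+].[O-]C1=CCC(OCc2ccccc2)=C1 | intermediate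
7 | 3-(benzyloxy)-5-methylcyclopent-2-en-1-one (racemic) | O=C1C(C)CC(OCc2ccccc2)=C1 | intermediate
8 | 3-(benzyloxy)-5-methylcyclopent-2-en-1-ol (racemic, cis/trans mixture) | OC1C(C)CC(OCc2ccccc2)=C1 | intermediate
9 | 1,3-bis(benzyloxy)-4-methylcyclopent-1-ene (racemic, cis/trans mixture) | CC1CC(OCc2ccccc2)=CC1OCc1ccccc1 | intermediate
10 | cis-anti-cis 5-4-5 photoadduct: C2 ketone, 4β-OTBS, 1β-methyl, 5β-H, 6-OBn (on the ring A face of the cyclobutane), 9-OBn, 8-methyl (C8/C9 epimers) | O=C1C[C@H](O[Si](C)(C)C(C)(C)C)[C@H]2[C@]3(OCc4ccccc4)CC(C)C(OCc4ccccc4)[C@@H]3[C@]21C | intermediate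
11 | C2 ethylene ketal of 10 | O1CCOC12C[C@H](O[Si](C)(C)C(C)(C)C)[C@H]3[C@]4(OCc5ccccc5)CC(C)C(OCc5ccccc5)[C@@H]4[C@]32C | intermediate
12 | tricyclic diol: tertiary C6–OH, secondary C9–OH, C2 ketal, 4β-OTBS | O1CCOC12C[C@H](O[Si](C)(C)C(C)(C)C)[C@H]3[C@]4(O)CC(C)C(O)[C@@H]4[C@]32C | intermediate
13 | cyclobutanol ketone: C6–OH, C9 ketone (not isolated) | O1CCOC12C[C@H](O[Si](C)(C)C(C)(C)C)[C@H]3[C@]4(O)CC(C)C(=O)[C@@H]4[C@]32C | intermediate
14 | cis-fused (5β-H) hydroazulene-6,9-dione: C2 ketal, 4β-OTBS, 1β-methyl, 8-methyl (C8 epimers) | O1CCOC12C[C@H](O[Si](C)(C)C(C)(C)C)[C@H]3C(=O)CC(C)C(=O)C[C@]32C | intermediate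
15 | cis-fused 4β-hydroxy-6,9-dione, C2 ketal | O1CCOC12C[C@H](O)[C@H]3C(=O)CC(C)C(=O)C[C@]32C | intermediate
16 | trans-fused (5α-H) 4β-hydroxy-6,9-dione, C2 ketal | O1CCOC12C[C@H](O)[C@@H]3C(=O)CC(C)C(=O)C[C@]32C | intermediate
17 | trans-fused 4β-acetoxy-6α-hydroxy-9-ketone, C2 ketal | O1CCOC12C[C@H](OC(C)=O)[C@@H]3[C@@H](O)CC(C)C(=O)C[C@]32C | intermediate
18 | 4β-acetoxy-6α-(4-methoxybenzoyloxy)-9-ketone, C2 ketal | O1CCOC12C[C@H](OC(C)=O)[C@@H]3[C@@H](OC(=O)c4ccc(OC)cc4)CC(C)C(=O)C[C@]32C | intermediate
19 | C9 enol triflate (C8=C9), 4β-acetoxy, 6α-anisate, C2 ketal | O1CCOC12C[C@H](OC(C)=O)[C@@H]3[C@@H](OC(=O)c4ccc(OC)cc4)CC(C)=C(OS(=O)(=O)C(F)(F)F)C[C@]32C | intermediate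
20 | 4β-acetoxy-6α-anisoyloxy-8-ene, C2 ketal | O1CCOC12C[C@H](OC(C)=O)[C@@H]3[C@@H](OC(=O)c4ccc(OC)cc4)CC(C)=CC[C@]32C | intermediate
21 | 4β-hydroxy-6α-anisoyloxy-8-ene, C2 ketal | O1CCOC12C[C@H](O)[C@@H]3[C@@H](OC(=O)c4ccc(OC)cc4)CC(C)=CC[C@]32C | intermediate
22 | C4 ketone, 6α-anisoyloxy-8-ene, C2 ketal | O1CCOC12CC(=O)[C@@H]3[C@@H](OC(=O)c4ccc(OC)cc4)CC(C)=CC[C@]32C | intermediate
23 | 4β-hydroxy-4α-isopropyl-6α-anisoyloxy-8-ene, C2 ketal | O1CCOC12C[C@@](O)(C(C)C)[C@@H]3[C@@H](OC(=O)c4ccc(OC)cc4)CC(C)=CC[C@]32C | intermediate
24 | C2 ketone, 4β-hydroxy-4α-isopropyl-6α-anisoyloxy-8-ene | O=C1C[C@@](O)(C(C)C)[C@@H]2[C@@H](OC(=O)c3ccc(OC)cc3)CC(C)=CC[C@]21C | intermediate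
25 | 2β,4β-dihydroxy-4α-isopropyl-6α-anisoyloxy-8-ene | O[C@@H]1C[C@@](O)(C(C)C)[C@@H]2[C@@H](OC(=O)c3ccc(OC)cc3)CC(C)=CC[C@]21C | intermediate
26 | CNP0204191.1 | C/C=C(/C)C(=O)O[C@@H]1C[C@@](O)(C(C)C)[C@@H]2[C@@H](OC(=O)c3ccc(OC)cc3)CC(C)=CC[C@]21C | target

**Totals.** 22 steps in all. The longest linear sequence is 20 steps (steps 3–22, from cyclopentane-1,3-dione); the enone branch (steps 1–2) joins at step 7.

**Steps most likely to fail**

Step 7. Head-to-head addition, attack on the silyloxy-bearing face, or oxetane formation at the excited carbonyl could erode the photocycloaddition. The fallback reverses the roles of the partners in the classical de Mayo sense and forms the same two bonds. It sets out from 3 and 7. Enone 3 is ketalised as in step 8 to the allylic dioxolane (S)-tert-butyldimethyl[(6-methyl-1,4-dioxaspiro[4.4]non-6-en-8-yl)oxy]silane F1, which no longer absorbs. Vinylogous ester 7 is then irradiated (λ > 280 nm) in the presence of excess F1; its β-carbon C6 should bond to the less substituted alkene carbon C5 on the face anti to the silyloxy group, and closure at C1–C10 gives the β-benzyloxy cyclobutyl ketone F2. Hydrogenolysis (H2, Pd/C) of F2 gives 13, where the route is rejoined, and triethylamine converts it into 14.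

Step 12. The equilibrium may not favour the trans ring fusion strongly enough, or the β-hydroxy ketone may dehydrate under base. The fallback replaces thermodynamic by kinetic control, sets out from 14 and comes back at 16. Heating 14 with TMSCl and Et3N in DMF under equilibrating conditions should give the more substituted bis(trimethylsilyl enol ether) F3 (C5=C6 and C8=C9). Treating F3 with HF·pyridine at −40 °C → rt protonates the C5=C6 enol ether on the α-face, because the C1 methyl and the C4 silyloxy group both shield the β-face. The same reagent then removes the C4 silyl group and gives 16 directly.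

Step 15. Enolisation toward C10 instead of C8, or attack of the anhydride on the dioxolane, would spoil the triflate formation. The fallback avoids the enol triflate, sets out from 18 and comes back at 20. NaBH4 in MeOH at 0 °C reduces the lone ketone of 18 to the C9 carbinol F4 (esters inert). Dehydration of F4 with the Burgess reagent in benzene at 50 °C should proceed by syn-elimination toward the tertiary C8–H and give the more substituted alkene 20, so step 16 is skipped.

**Further compounds**

F1 | step 7 | (S)-tert-butyldimethyl[(6-methyl-1,4-dioxaspiro[4.4]non-6-en-8-yl)oxy]silane | O1CCOC12C[C@H](O[Si](C)(C)C(C)(C)C)C=C2C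
F2 | step 7 | cis-anti-cis 5-4-5 adduct with C2 ketal, 4β-OTBS, 6-OBn and C9 ketone (C8 epimers) | O1CCOC12C[C@H](O[Si](C)(C)C(C)(C)C)[C@H]3[C@]4(OCc5ccccc5)CC(C)C(=O)[C@@H]4[C@]32C
F3 | step 12 | 6,9-bis(trimethylsilyloxy)-5,8-diene with C2 ketal and 4β-OTBS | O1CCOC12C[C@H](O[Si](C)(C)C(C)(C)C)C3=C(O[Si](C)(C)C)CC(C)=C(O[Si](C)(C)C)C[C@]32C
F4 | step 15 | 4β-acetoxy-6α-(4-methoxybenzoyloxy)-9-hydroxy compound with C2 ketal (C8/C9 epimers) | O1CCOC12C[C@H](OC(C)=O)[C@@H]3[C@@H](OC(=O)c4ccc(OC)cc4)CC(C)C(O)C[C@]32C
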